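## Retrosynthetic overview

1. The target is read as (−)-epicatechin 3-O-gallate-(4β→6)-(−)-epicatechin 3-O-gallate-(4β→8)-(−)-epicatechin 3-O-gallate (all units 2R,3R, both interflavan bonds 3,4-trans). Cutting both interflavan bonds (C4–C6 and C4–C8, Friedel–Crafts type, 4β directed by the 3-O-galloyl group) gives three forms of one protected monomer: a 4-hydroxy-6,8-dibromo top unit, a 4β-arylsulfanyl-8-bromo middle unit and a 4-deoxy bottom unit.
2. All three come from one protected 2,3-cis-flavan-3,4-diol 3-gallate, and this comes from a 2,3-cis-3-oxyflavan-4-one.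
3. The flavan-4-one is made in one pot from a 2-fluoroaryl alkoxymethyl ketone and 3,4-bis(benzyloxy)benzaldehyde: a syn boron aldol reaction forms C2–C3, then SNAr of the aldolate oxygen on the ortho C–F forms O1–C8a and closes the pyran ring.
4. Enabling feature: in every C ring the O1–C2(H)Ar unit is a former ArCH=O; a ketone at C4 makes C3 an enolizable α-oxy carbon and, being ortho to aryl carbon C8a, makes a fluoride there displaceable. The same C4 carbonyl later becomes the interflavan carbocation (top, middle) or CH2 (bottom).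
5. Ring order: A and B rings are bought as arenes; the pyran C ring is formed once (step 5) and serves all three units. Then C4(top)–C6(middle) is formed, then C4(middle)–C8(bottom); hydrogenolysis removes 21 benzyl groups and 3 bromine caps.

Key step: step 5

Assumption (a): (−)-Ipc2BOTf (from (+)-α-pinene, pre-formed) is taken to give the (2S,3R)-aldol; should a first run show the opposite sense, (+)-Ipc2BOTf is used with no other change, and the enol borinate, the aldolate and the borinic acid then carry mirror-image Ipc groups.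
Assumption (b): the flavan-3,4-diol 3-gallate and its two brominated derivatives are carried as C4-epimer mixtures (3,4-cis expected to dominate), since C4 is ionized or deoxygenated in the following step.

## Route

Step 1
Reactants: 1 5-fluorobenzene-1,3-diol
Product: 2 1,3-bis(benzyloxy)-5-fluorobenzene
Conditions: BnBr (2.3 equiv), K2CO3, DMF, rt
Reagents that add atoms: benzyl bromide, BrCc1ccccc1
Why: Williamson O-benzylation (SN2) of both phenols; no stereocentre is involved.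

Step 2
Reactants: 2 1,3-bis(benzyloxy)-5-fluorobenzene
Product: 3 1,5-bis(benzyloxy)-2-bromo-3-fluorobenzene
Conditions: NBS (1.0 equiv), MeCN, 0 °C
Reagents that add atoms: N-bromosuccinimide, O=C1CCC(=O)N1Br
Why: Electrophilic aromatic bromination should go para to one benzyloxy group and ortho to the other (next to F), because the position between the two benzyloxy groups is the more hindered one.

Step 3
Reactants: 4 (4-methoxyphenyl)methanol; 5 2-chloro-N-methoxy-N-methylacetamide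
Product: 6 N-methoxy-2-[(4-methoxybenzyl)oxy]-N-methylacetamide
Conditions: NaH, THF, 0 °C → rt
Reagents that add atoms: none
Why: Williamson etherification (SN2) of the alkoxide of 4 with the α-chloro Weinreb amide.

Step 4
Reactants: 3 1,5-bis(benzyloxy)-2-bromo-3-fluorobenzene; 6 N-methoxy-2-[(4-methoxybenzyl)oxy]-N-methylacetamide
Product: 8 1-[2,4-bis(benzyloxy)-6-fluorophenyl]-2-[(4-methoxybenzyl)oxy]ethan-1-one, via aryllithium 7 (not isolated)
Conditions: n-BuLi (1.05 equiv), THF, −78 °C; then 6, −78 °C; aq. NH4Cl at −78 °C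
Reagents that add atoms: none
Why: Bromine–lithium exchange followed by Weinreb ketone synthesis; the chelated tetrahedral adduct stops over-addition, and keeping the ortho-fluoroaryllithium at −78 °C avoids LiF loss to an aryne.

Step 5
Reactants: 8 1-[2,4-bis(benzyloxy)-6-fluorophenyl]-2-[(4-methoxybenzyl)oxy]ethan-1-one; 9 3,4-bis(benzyloxy)benzaldehyde
Product: 13 (2R,3S)-5,7-bis(benzyloxy)-2-[3,4-bis(benzyloxy)phenyl]-3-[(4-methoxybenzyl)oxy]chroman-4-one (2,3-cis), via Z-enol diisopinocampheylborinate 10 (not isolated), via boron syn-aldolate 11 (not isolated), via free syn-aldol 12 (not isolated)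
Conditions: (−)-Ipc2BOTf (1.8 equiv), i-Pr2NEt, CH2Cl2, −78 °C; 9, −78 → −20 °C; then K2CO3, DMF–H2O, 0 °C → rt
Reagents that add atoms: none
Why: Soft enolization of 8 (only the CH2OPMB side can enolize) should give the Z-enol borinate 10, which adds to 9 through a closed chair (Zimmerman–Traxler) transition state and forms C2–C3 as the 2,3-syn aldolate 11; aqueous carbonate then frees the C2 oxygen of 12, which displaces the ortho fluoride by addition–elimination (SNAr through a Meisenheimer complex stabilized by the C4 carbonyl) and forms O1–C8a. The closest known reaction types are the enantioselective boron aldol reaction of ketones through diisopinocampheylboron enolates (glycolate-type syn aldol of α-alkoxy ketones) and the base-mediated SNAr cyclization of β-hydroxy 2-fluoroaryl ketones to chroman-4-ones. The pyran ring closes by ipso attack of O1 on C8a with the tether anchored at the ortho carbon C4a, a six-membered closure that is formally 6-endo-trig across the C4a=C8a bond relaying the charge to the C4 carbonyl, a favoured mode. C3 and C2 are both set in the aldol event, the syn relation by the Z-enolate geometry in the chair and the absolute sense by the isopinocampheyl ligands; the SNAr step creates no stereocentre and leaves the C2–O1 bond intact, so syn becomes 2,3-cis. The step needs only O1 to cyclize (O3 is blocked as its PMB ether, so no five-membered benzofuranone can form), an activated C–F bond (it is ortho to the C4 ketone and meta to both benzyloxy groups), and no retro-aldol or C3 epimerization (hence carbonate at or below rt and short contact).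

Step 6
Reactants: 13 (2R,3S)-5,7-bis(benzyloxy)-2-[3,4-bis(benzyloxy)phenyl]-3-[(4-methoxybenzyl)oxy]chroman-4-one
Product: 14 (2R,3S)-5,7-bis(benzyloxy)-2-[3,4-bis(benzyloxy)phenyl]-3-hydroxychroman-4-one
Conditions: DDQ (1.3 equiv), CH2Cl2–pH 7 buffer, 0 °C
Reagents that add atoms: none
Why: Oxidative PMB-ether cleavage under neutral buffered conditions should spare the less electron-rich benzyl ethers and the base-sensitive C3 centre next to the ketone.

Step 7
Reactants: 14 (2R,3S)-5,7-bis(benzyloxy)-2-[3,4-bis(benzyloxy)phenyl]-3-hydroxychroman-4-one; 15 3,4,5-tris(benzyloxy)benzoyl chloride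
Product: 16 (2R,3S)-5,7-bis(benzyloxy)-2-[3,4-bis(benzyloxy)phenyl]-4-oxochroman-3-yl 3,4,5-tris(benzyloxy)benzoate
Conditions: pyridine, DMAP (cat.), CH2Cl2, 0 °C
Reagents that add atoms: none
Why: DMAP-catalysed O-acylation of the secondary alcohol with an acid chloride; the C3–O bond is not broken, so configuration is retained.

Step 8
Reactants: 16 (2R,3S)-5,7-bis(benzyloxy)-2-[3,4-bis(benzyloxy)phenyl]-4-oxochroman-3-yl 3,4,5-tris(benzyloxy)benzoate
Product: 17 5,7,3',4'-tetra-O-benzyl-4-hydroxy-(−)-epicatechin 3-O-(3,4,5-tri-O-benzylgallate) (C4 epimers)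
Conditions: NaBH4, CeCl3·7H2O, THF–MeOH, −40 → 0 °C
Reagents that add atoms: none
Why: Luche 1,2-reduction of the aryl ketone at low temperature should leave the gallate ester in place; the C4 configuration is immaterial because C4 is ionized or deoxygenated next.

Step 9
Reactants: 17 5,7,3',4'-tetra-O-benzyl-4-hydroxy-(−)-epicatechin 3-O-(3,4,5-tri-O-benzylgallate)
Product: 18 8-bromo-5,7,3',4'-tetra-O-benzyl-4-hydroxy-(−)-epicatechin 3-O-(3,4,5-tri-O-benzylgallate) (C4 epimers)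
Conditions: NBS (1.0 equiv), CH2Cl2, −78 → −40 °C
Reagents that add atoms: N-bromosuccinimide, O=C1CCC(=O)N1Br
Why: Electrophilic aromatic bromination should occur at C8, the less hindered of the two activated A-ring positions in 5,7-di-O-benzylflavans; the bromine is the cap that later forces attack at C6.

Step 10
Reactants: 18 8-bromo-5,7,3',4'-tetra-O-benzyl-4-hydroxy-(−)-epicatechin 3-O-(3,4,5-tri-O-benzylgallate)
Product: 19 8-bromo-5,7,3',4'-tetra-O-benzyl-4β-[(2,6-dimethylphenyl)sulfanyl]-(−)-epicatechin 3-O-(3,4,5-tri-O-benzylgallate) (2,3-cis-3,4-trans)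
Conditions: 2,6-Me2C6H3SH (3 equiv), BF3·OEt2, CH2Cl2, −78 → −30 °C
Reagents that add atoms: 2,6-dimethylbenzenethiol, Cc1cccc(C)c1S
Why: Lewis-acid thiolysis (SN1 at C4 through the benzylic cation bridged by the 3-O-galloyl group as a dioxolanylium ion); the thiol enters anti to the 3-O-acyl group, which sets C4 as 4β (3,4-trans).

Step 11
Reactants: 17 5,7,3',4'-tetra-O-benzyl-4-hydroxy-(−)-epicatechin 3-O-(3,4,5-tri-O-benzylgallate)
Product: 20 6,8-dibromo-5,7,3',4'-tetra-O-benzyl-4-hydroxy-(−)-epicatechin 3-O-(3,4,5-tri-O-benzylgallate) (C4 epimers)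
Conditions: NBS (2.2 equiv), CH2Cl2, −40 → 0 °C
Reagents that add atoms: N-bromosuccinimide, O=C1CCC(=O)N1Br
Why: Exhaustive electrophilic bromination of both free A-ring positions, so that the electrophilic top unit can no longer act as a nucleophile.

Step 12
Reactants: 17 5,7,3',4'-tetra-O-benzyl-4-hydroxy-(−)-epicatechin 3-O-(3,4,5-tri-O-benzylgallate)
Product: 21 5,7,3',4'-tetra-O-benzyl-(−)-epicatechin 3-O-(3,4,5-tri-O-benzylgallate)
Conditions: Et3SiH (20 equiv), TFA, CH2Cl2, −78 → −20 °C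
Reagents that add atoms: none
Why: Ionic hydrogenation (Kursanov–Parnes reduction) of the doubly activated benzylic alcohol; the large excess of silane should outcompete alkylation of a second A ring by the C4 cation.

Step 13
Reactants: 20 6,8-dibromo-5,7,3',4'-tetra-O-benzyl-4-hydroxy-(−)-epicatechin 3-O-(3,4,5-tri-O-benzylgallate); 19 8-bromo-5,7,3',4'-tetra-O-benzyl-4β-[(2,6-dimethylphenyl)sulfanyl]-(−)-epicatechin 3-O-(3,4,5-tri-O-benzylgallate)
Product: 22 (4β→6)-linked dimer of the 6,8-dibromo top unit and the 8-bromo-4β-arylsulfanyl middle unit (both per-O-benzylated 3-O-gallates)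
Conditions: 19 (2 equiv), BF3·OEt2, 4 Å MS, CH2Cl2, −78 → −20 °C
Reagents that add atoms: none
Why: Friedel–Crafts-type interflavan coupling (SN1 at C4 of 20 under hard Lewis-acid activation); C6 is the only free A-ring position of 19, its hindered aryl sulfide is inert to BF3 (orthogonal activation), and attack anti to the participating 3-O-galloyl group sets the top C4 as 4β (3,4-trans).

Step 14
Reactants: 22 (4β→6)-linked dimer; 21 5,7,3',4'-tetra-O-benzyl-(−)-epicatechin 3-O-(3,4,5-tri-O-benzylgallate)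
Product: 23 tribromo-henicosa-O-benzyl epicatechin 3-O-gallate-(4β→6)-epicatechin 3-O-gallate-(4β→8)-epicatechin 3-O-gallate
Conditions: 21 (3 equiv), AgBF4, THF, 0 °C → rt, dark
Reagents that add atoms: none
Why: Thiophilic Ag(I) activation of the C4–S bond gives the middle-unit C4 cation, which is captured by C8 of 21 (more nucleophilic than C6) anti to the 3-O-galloyl group, setting the middle C4 as 4β; 22 has no free A-ring position and cannot self-condense.

Step 15
Reactants: 23 tribromo-henicosa-O-benzyl trimer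
Product: 24 (−)-epicatechin 3-O-gallate-(4β→6)-(−)-epicatechin 3-O-gallate-(4β→8)-(−)-epicatechin 3-O-gallate (CNP0183218.1)
Conditions: H2 (1 atm), 20% Pd(OH)2/C, Et3N (3.5 equiv), THF–MeOH–H2O, rt
Reagents that add atoms: none
Why: Catalytic hydrogenolysis should cleave all 21 benzyl ethers and the three aryl C–Br bonds without touching the gallate esters, the interflavan bonds or any stereocentre.

## Compound list

1 | 5-fluorobenzene-1,3-diol | Oc1cc(O)cc(F)c1 | starting material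
2 | 1,3-bis(benzyloxy)-5-fluorobenzene | Fc1cc(OCc2ccccc2)cc(OCc2ccccc2)c1 | intermediate
3 | 1,5-bis(benzyloxy)-2-bromo-3-fluorobenzene | Fc1cc(OCc2ccccc2)cc(OCc2ccccc2)c1Br | intermediate
4 | (4-methoxyphenyl)methanol | COc1ccc(CO)cc1 | starting material
5 | 2-chloro-N-methoxy-N-methylacetamide | CON(C)C(=O)CCl | starting material
6 | N-methoxy-2-[(4-methoxybenzyl)oxy]-N-methylacetamide | COc1ccc(COCC(=O)N(C)OC)cc1 | intermediate
7 | [2,4-bis(benzyloxy)-6-fluorophenyl]lithium | [Li]c1c(F)cc(OCc2ccccc2)cc1OCc1ccccc1 | intermediate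
8 | 1-[2,4-bis(benzyloxy)-6-fluorophenyl]-2-[(4-methoxybenzyl)oxy]ethan-1-one | COc1ccc(COCC(=O)c2c(F)cc(OCc3ccccc3)cc2OCc2ccccc2)cc1 | intermediate
9 | 3,4-bis(benzyloxy)benzaldehyde | O=Cc1ccc(OCc2ccccc2)c(OCc2ccccc2)c1 | starting material
10 | (Z)-enol diisopinocampheylborinate of 8 (O–B cis to OPMB) | COc1ccc(CO/C=C(\OB([C@@H]5C[C@@H]6C[C@@H](C6(C)C)[C@H]5C)[C@@H]5C[C@@H]6C[C@@H](C6(C)C)[C@H]5C)c2c(F)cc(OCc9ccccc9)cc2OCc9ccccc9)cc1 | intermediate
11 | (2S,3R)-syn-aldolate, O-diisopinocampheylboryl derivative of 12 | COc1ccc(CO[C@@H]([C@H](OB([C@@H]5C[C@@H]6C[C@@H](C6(C)C)[C@H]5C)[C@@H]5C[C@@H]6C[C@@H](C6(C)C)[C@H]5C)c2ccc(OCc9ccccc9)c(OCc9ccccc9)c2)C(=O)c2c(F)cc(OCc9ccccc9)cc2OCc9ccccc9)cc1 | intermediate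
12 | (2S,3R)-1-[2,4-bis(benzyloxy)-6-fluorophenyl]-3-[3,4-bis(benzyloxy)phenyl]-3-hydroxy-2-[(4-methoxybenzyl)oxy]propan-1-one | COc1ccc(CO[C@@H]([C@H](O)c2ccc(OCc9ccccc9)c(OCc9ccccc9)c2)C(=O)c2c(F)cc(OCc9ccccc9)cc2OCc9ccccc9)cc1 | intermediate
13 | (2R,3S)-5,7-bis(benzyloxy)-2-[3,4-bis(benzyloxy)phenyl]-3-[(4-methoxybenzyl)oxy]chroman-4-one (2,3-cis) | COc1ccc(CO[C@@H]2C(=O)c3c(OCc9ccccc9)cc(OCc9ccccc9)cc3O[C@@H]2c2ccc(OCc9ccccc9)c(OCc9ccccc9)c2)cc1 | intermediate
14 | (2R,3S)-5,7-bis(benzyloxy)-2-[3,4-bis(benzyloxy)phenyl]-3-hydroxychroman-4-one | O[C@@H]1C(=O)c2c(OCc9ccccc9)cc(OCc9ccccc9)cc2O[C@@H]1c1ccc(OCc9ccccc9)c(OCc9ccccc9)c1 | intermediate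
15 | 3,4,5-tris(benzyloxy)benzoyl chloride | O=C(Cl)c1cc(OCc2ccccc2)c(OCc2ccccc2)c(OCc2ccccc2)c1 | starting material
16 | (2R,3S)-5,7-bis(benzyloxy)-2-[3,4-bis(benzyloxy)phenyl]-4-oxochroman-3-yl 3,4,5-tris(benzyloxy)benzoate | O=C(O[C@@H]1C(=O)c2c(OCc9ccccc9)cc(OCc9ccccc9)cc2O[C@@H]1c1ccc(OCc9ccccc9)c(OCc9ccccc9)c1)c1cc(OCc9ccccc9)c(OCc9ccccc9)c(OCc9ccccc9)c1 | intermediate
17 | 5,7,3',4'-tetra-O-benzyl-4-hydroxy-(−)-epicatechin 3-O-(3,4,5-tri-O-benzylgallate), (2R,3R), C4 epimers | O=C(O[C@@H]1C(O)c2c(OCc9ccccc9)cc(OCc9ccccc9)cc2O[C@@H]1c1ccc(OCc9ccccc9)c(OCc9ccccc9)c1)c1cc(OCc9ccccc9)c(OCc9ccccc9)c(OCc9ccccc9)c1 | intermediate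
18 | 8-bromo derivative of 17 (C4 epimers) | O=C(O[C@@H]1C(O)c2c(OCc9ccccc9)cc(OCc9ccccc9)c(Br)c2O[C@@H]1c1ccc(OCc9ccccc9)c(OCc9ccccc9)c1)c1cc(OCc9ccccc9)c(OCc9ccccc9)c(OCc9ccccc9)c1 | intermediate
19 | 8-bromo-5,7,3',4'-tetra-O-benzyl-4β-[(2,6-dimethylphenyl)sulfanyl]-(−)-epicatechin 3-O-(3,4,5-tri-O-benzylgallate) (2,3-cis-3,4-trans) | O=C(O[C@@H]1[C@@H](Sc2c(C)cccc2C)c2c(OCc9ccccc9)cc(OCc9ccccc9)c(Br)c2O[C@@H]1c1ccc(OCc9ccccc9)c(OCc9ccccc9)c1)c1cc(OCc9ccccc9)c(OCc9ccccc9)c(OCc9ccccc9)c1 | intermediate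
20 | 6,8-dibromo derivative of 17 (C4 epimers) | O=C(O[C@@H]1C(O)c2c(OCc9ccccc9)c(Br)c(OCc9ccccc9)c(Br)c2O[C@@H]1c1ccc(OCc9ccccc9)c(OCc9ccccc9)c1)c1cc(OCc9ccccc9)c(OCc9ccccc9)c(OCc9ccccc9)c1 | intermediate
21 | 5,7,3',4'-tetra-O-benzyl-(−)-epicatechin 3-O-(3,4,5-tri-O-benzylgallate), (2R,3R) | O=C(O[C@@H]1Cc2c(OCc9ccccc9)cc(OCc9ccccc9)cc2O[C@@H]1c1ccc(OCc9ccccc9)c(OCc9ccccc9)c1)c1cc(OCc9ccccc9)c(OCc9ccccc9)c(OCc9ccccc9)c1 | intermediate
22 | [6,8-dibromo-tetra-O-benzyl-epicatechin 3-O-(tri-O-benzylgallate)]-(4β→6)-[8-bromo-4β-(2,6-dimethylphenylsulfanyl)-tetra-O-benzyl-epicatechin 3-O-(tri-O-benzylgallate)] | O=C(O[C@@H]1[C@@H](c2c(OCc9ccccc9)c(Br)c3c(c2OCc9ccccc9)[C@H](Sc2c(C)cccc2C)[C@@H](OC(=O)c2cc(OCc9ccccc9)c(OCc9ccccc9)c(OCc9ccccc9)c2)[C@@H](c2ccc(OCc9ccccc9)c(OCc9ccccc9)c2)O3)c2c(OCc9ccccc9)c(Br)c(OCc9ccccc9)c(Br)c2O[C@@H]1c1ccc(OCc9ccccc9)c(OCc9ccccc9)c1)c1cc(OCc9ccccc9)c(OCc9ccccc9)c(OCc9ccccc9)c1 | intermediate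
23 | tribromo-henicosa-O-benzyl trimer: top unit 6,8-dibromo, middle unit 8-bromo, linkages (4β→6) and (4β→8), all phenols as benzyl ethers | O=C(O[C@@H]1[C@@H](c2c(OCc9ccccc9)c(Br)c3c(c2OCc9ccccc9)[C@H](c2c(OCc9ccccc9)cc(OCc9ccccc9)c4c2O[C@H](c2ccc(OCc9ccccc9)c(OCc9ccccc9)c2)[C@H](OC(=O)c2cc(OCc9ccccc9)c(OCc9ccccc9)c(OCc9ccccc9)c2)C4)[C@@H](OC(=O)c2cc(OCc9ccccc9)c(OCc9ccccc9)c(OCc9ccccc9)c2)[C@@H](c2ccc(OCc9ccccc9)c(OCc9ccccc9)c2)O3)c2c(OCc9ccccc9)c(Br)c(OCc9ccccc9)c(Br)c2O[C@@H]1c1ccc(OCc9ccccc9)c(OCc9ccccc9)c1)c1cc(OCc9ccccc9)c(OCc9ccccc9)c(OCc9ccccc9)c1 | intermediate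
24 | (−)-epicatechin 3-O-gallate-(4β→6)-(−)-epicatechin 3-O-gallate-(4β→8)-(−)-epicatechin 3-O-gallate (CNP0183218.1) | O=C(O[C@@H]1[C@@H](c2c(O)cc3c(c2O)[C@H](c2c(O)cc(O)c4c2O[C@H](c2ccc(O)c(O)c2)[C@H](OC(=O)c2cc(O)c(O)c(O)c2)C4)[C@@H](OC(=O)c2cc(O)c(O)c(O)c2)[C@@H](c2ccc(O)c(O)c2)O3)c2c(O)cc(O)cc2O[C@@H]1c1ccc(O)c(O)c1)c1cc(O)c(O)c(O)c1 | target

## Step count and risks

Total step count: 15. Longest linear sequence: 12 steps (1, 2, 4, 5, 6, 7, 8, 9, 10, 13, 14, 15).

Steps most likely to fail: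

1. Step 5. Facial control by the isopinocampheyl ligands may be insufficient with an electron-rich aryl aldehyde, and under the carbonate conditions the aldol may revert or C3 may epimerize toward the 2,3-trans series before or after ring closure. The fallback for step 5 sets out from 9 and comes back to the route at 13; it separates the two bond formations and sets both stereocentres with a covalently bound auxiliary. Commercial [(4-methoxybenzyl)oxy]acetic acid is joined to (S)-4-benzyloxazolidin-2-one through its pivalic mixed anhydride and the lithiated auxiliary, which gives (S)-4-benzyl-3-{[(4-methoxybenzyl)oxy]acetyl}oxazolidin-2-one F1. An Evans syn aldol reaction of imide F1 with 9, run with Bu2BOTf and Et3N in CH2Cl2 from −78 to 0 °C, gives (S)-4-benzyl-3-{(2S,3R)-3-[3,4-bis(benzyloxy)phenyl]-3-hydroxy-2-[(4-methoxybenzyl)oxy]propanoyl}oxazolidin-2-one F2. Transamidation of aldol imide F2 with MeNHOMe·HCl and AlMe3 gives (2S,3R)-3-[3,4-bis(benzyloxy)phenyl]-3-hydroxy-N-methoxy-2-[(4-methoxybenzyl)oxy]-N-methylpropanamide F3 and returns the auxiliary. Addition of an excess of aryllithium 7, made from 3 as in step 4, to Weinreb amide F3 at −78 °C then gives 12 as an isolated compound, and a brief treatment with K2CO3 in DMF at 0 °C closes it to 13.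

2. Step 13. Attack by C6 of the brominated, sulfur-bearing middle unit may be too slow, so that the top-unit cation decomposes or the arylsulfanyl group migrates between units through sulfonium ions. The fallback for step 13 sets out from 20 and 21 and comes back to the route at 23; it replaces the orthogonal sulfide by a late oxidation at C4. Bromination of 21 with NBS gives 8-bromo-5,7,3',4'-tetra-O-benzyl-(−)-epicatechin 3-O-(3,4,5-tri-O-benzylgallate) F4. Coupling of bromide F4 with 20 under BF3·OEt2 or TMSOTf gives the (4β→6) dimer of the 6,8-dibromo top unit and the 8-bromo middle unit with C4H2 in the middle unit F5. Oxidation of dimer F5 with DDQ in the presence of 2-ethoxyethanol, at its only benzylic CH2 group, gives the same dimer with a 4β-(2-ethoxyethoxy) group at C4 of the middle unit F6. Coupling of acetal-type ether F6 with an excess of 21 under TMSOTf gives 23 directly, so that step 14 is bypassed as well.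

3. Step 12. Alkylation of the A ring of a second molecule by the C4 cation may compete with hydride transfer and lead to oligomers. The fallback for step 12 sets out from 15 and comes back to the route at 21; it takes the bottom unit alone from the chiral pool. Commercial (−)-epicatechin is O-benzylated at its four phenols with BnBr and K2CO3 in DMF to give 5,7,3',4'-tetra-O-benzyl-(−)-epicatechin F7. Acylation of alcohol F7 with 15 in the presence of pyridine and DMAP gives 21.

Further compounds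
F1 | step 5 | (S)-4-benzyl-3-{[(4-methoxybenzyl)oxy]acetyl}oxazolidin-2-one | COc1ccc(COCC(=O)N2[C@@H](Cc3ccccc3)COC2=O)cc1
F2 | step 5 | (S)-4-benzyl-3-{(2S,3R)-3-[3,4-bis(benzyloxy)phenyl]-3-hydroxy-2-[(4-methoxybenzyl)oxy]propanoyl}oxazolidin-2-one | COc1ccc(CO[C@@H]([C@H](O)c2ccc(OCc9ccccc9)c(OCc9ccccc9)c2)C(=O)N2[C@@H](Cc3ccccc3)COC2=O)cc1
F3 | step 5 | (2S,3R)-3-[3,4-bis(benzyloxy)phenyl]-3-hydroxy-N-methoxy-2-[(4-methoxybenzyl)oxy]-N-methylpropanamide | COc1ccc(CO[C@@H]([C@H](O)c2ccc(OCc9ccccc9)c(OCc9ccccc9)c2)C(=O)N(C)OC)cc1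
F4 | step 13 | 8-bromo-5,7,3',4'-tetra-O-benzyl-(−)-epicatechin 3-O-(3,4,5-tri-O-benzylgallate) | O=C(O[C@@H]1Cc2c(OCc9ccccc9)cc(OCc9ccccc9)c(Br)c2O[C@@H]1c1ccc(OCc9ccccc9)c(OCc9ccccc9)c1)c1cc(OCc9ccccc9)c(OCc9ccccc9)c(OCc9ccccc9)c1
F5 | step 13 | (4β→6) dimer of the 6,8-dibromo top unit and the 8-bromo middle unit with C4H2 in the middle unit | O=C(O[C@@H]1[C@@H](c2c(OCc9ccccc9)c(Br)c3c(c2OCc9ccccc9)C[C@@H](OC(=O)c2cc(OCc9ccccc9)c(OCc9ccccc9)c(OCc9ccccc9)c2)[C@@H](c2ccc(OCc9ccccc9)c(OCc9ccccc9)c2)O3)c2c(OCc9ccccc9)c(Br)c(OCc9ccccc9)c(Br)c2O[C@@H]1c1ccc(OCc9ccccc9)c(OCc9ccccc9)c1)c1cc(OCc9ccccc9)c(OCc9ccccc9)c(OCc9ccccc9)c1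
F6 | step 13 | the same dimer with a 4β-(2-ethoxyethoxy) group at C4 of the middle unit | O=C(O[C@@H]1[C@@H](c2c(OCc9ccccc9)c(Br)c3c(c2OCc9ccccc9)[C@H](OCCOCC)[C@@H](OC(=O)c2cc(OCc9ccccc9)c(OCc9ccccc9)c(OCc9ccccc9)c2)[C@@H](c2ccc(OCc9ccccc9)c(OCc9ccccc9)c2)O3)c2c(OCc9ccccc9)c(Br)c(OCc9ccccc9)c(Br)c2O[C@@H]1c1ccc(OCc9ccccc9)c(OCc9ccccc9)c1)c1cc(OCc9ccccc9)c(OCc9ccccc9)c(OCc9ccccc9)c1
F7 | step 12 | 5,7,3',4'-tetra-O-benzyl-(−)-epicatechin | O[C@@H]1Cc2c(OCc9ccccc9)cc(OCc9ccccc9)cc2O[C@@H]1c1ccc(OCc9ccccc9)c(OCc9ccccc9)c1
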